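Left-handed substrate has two exits, which compare like two first-order time constants: coupling with dissolved coupling partner, and the leak into achiral form, from which side product forms.

left-handed substrate 0.10 M; gas 7.6 mM (held); right-handed substrate 0.10 M; time 15 min

1. amount of left-handed product at 15 min, in percent of the left-handed substrate and right-handed substrate together charged
2. the change that raises the amount of left-handed product at 15 min, in percent of the left-handed substrate and right-handed substrate together charged most ("none" if none brings more than 2 percentage points) (spring / noon / none)
3. amount of left-handed product at 15 min, in percent of the left-handed substrate and right-handed substrate together charged, after spring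

- spring: doubling the transfer coefficient of step 3, all else as stated
- noon: doubling the saturation concentration of gas, all else as stated

- coupling partner is single-handed; left-handed substrate and right-handed substrate are mirror images of each other, charged as a racemate, each of them at the stated concentration
- at the start none of coupling partner is dissolved
- run time (flask): 15 min
- the handed part of coupling partner does not stay in what it makes, so the products of the two hands are mirror images too

    right-handed substrate ⇌ achiral form (K5 = 0.64, k5 = 4.8 × 10⁻⁴ /s)
    achiral form → side product (k2 = 0.012 /s)
    gas ⇌ coupling partner, rate k3*(csat - [coupling partner]) (k3 = 0.014 /s, csat = 7.6 mM)
    coupling partner + left-handed substrate → left-handed product (k4 = 0.21 /M/s)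
    left-handed substrate ⇌ achiral form (K5 = 0.64, k5 = 4.8 × 10⁻⁴ /s)
    coupling partner + right-handed substrate → right-handed product (k6 = 0.068 /M/s)
    coupling partner ⇌ dormant form (K7 = 11, k7 = 2.1 × 10⁻⁴ /s)

Dissolved coupling partner relaxes with a half-life of 0.276 min, much shorter than the run, so my reckoning balances gas transfer against consumption at the charged substrate levels and gets a quasi-steady [coupling partner] of 2.55 mM. Coupling is then pseudo-first-order, at 5.35 × 10⁻⁴ /s against the leak's forward 4.8 × 10⁻⁴ /s. Dividing one rate by the sum of both removes time and gives 52.7%: this is the coupling share, the part of lost left-handed substrate that becomes left-handed product. Decay at the summed rate for 15 min then gives y of 15.8%. In this reckoning spring raises [coupling partner] to 3.81 mM and y to 21.4%. Noon raises them to 5.09 mM and 25.9%, so this reckoning picks noon.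

The forecast is higher than this reckoning: y of 18.5% (17% to 20%), yb of 24.5% (22.5% to 26.5%), and noon as best, since that change “gives the same or greater driving flux with no extra first-order return term”.

The simulation gives y of 18.6%, yb of 24.4% and noon as best, with gains of 13 percentage points for noon and 5.8 points for spring.

In this flask [coupling partner] reads 4.03 mM at 15.0 min, not 2.55 mM, and left-handed substrate has lost 31 points. The coupling share turns that loss into 16.3%, against 18.6% in this flask. The neighbouring flask read at 6.0 min has lost 15 points of left-handed substrate, which the coupling share turns into 7.82%, and that flask holds 8.18% left-handed product.

The constants used here are made up; the result is computed.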